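**Retrosynthetic overview**
1. Target 35 comes from 33 by desilylation and ester hydrolysis. 33 is cut at the C2–C3 bond into alkyl triflate 32 and ynoate 28, joined by a new copper-hydride reductive α-alkylation that also sets the 2Z acrylate.
2. 32 is cut at C8–C9 into alkenyl iodide 8 and triene 20 (9-BBN hydroboration, then B-alkyl Suzuki–Miyaura coupling; 7E alkene).
3. 8 comes from (R)-carvone by epoxidation, Eschenmoser–Tanabe ring opening, reduction and hydrozirconation–iodination. The carvone stereocentre becomes C5, the only stereocentre of the target.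
4. 20 comes from neryl acetate (11Z alkene bought in) by terminal alkene cleavage, Still–Gennari olefination (15Z) and methylenation. 28 comes from furan-3-ylmethanol and 1-(trimethylsilyl)propyne.
5. Rings: none is built. The furan is purchased, the carvone ring is opened in step 2, and the oxiranes of 2 and 10 are transient.

Assumption: the SMILES is read as 5R with 2Z (carboxyl cis to the furylethyl chain), 7E, 11Z and 15Z (CH2OH cis to the chain); the Still–Gennari propionate is used as its commercial ethyl ester.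

**Route**

Step 1
Reactants: 1 (R)-(−)-carvone
Product: 2 (1R,4R,6R)-1-methyl-4-(prop-1-en-2-yl)-7-oxabicyclo[4.1.0]heptan-2-one
Conditions: 30% aq. H2O2, NaOH (cat.), MeOH, 0 °C
Reagents that add atoms: hydrogen peroxide, OO
Why: Weitz–Scheffer nucleophilic epoxidation, in which hydroperoxide adds to the enone anti to the isopropenyl group while the isolated alkene is inert; the two oxirane stereocentres are erased in step 2 and the carvone stereocentre is untouched.

Step 2
Reactants: 2 (1R,4R,6R)-1-methyl-4-(prop-1-en-2-yl)-7-oxabicyclo[4.1.0]heptan-2-one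
Product: 4 (3S)-3-(prop-1-en-2-yl)hept-5-ynal, via p-toluenesulfonylhydrazone 3 (not isolated)
Conditions: TsNHNH2 (1.0 equiv), CH2Cl2/AcOH 1:1, −20 °C → rt
Reagents that add atoms: none
Why: Eschenmoser–Tanabe fragmentation, in which the hydrazone opens the oxirane and then fragments with loss of N2 and sulfinate, cutting the ring between the former enone α- and β-carbons to give the but-2-ynyl arm and the aldehyde arm without touching the stereocentre.

Step 3
Reactants: 4 (3S)-3-(prop-1-en-2-yl)hept-5-ynal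
Product: 5 (3S)-3-(prop-1-en-2-yl)hept-5-yn-1-ol
Conditions: NaBH4, MeOH, 0 °C
Reagents that add atoms: none
Why: Chemoselective borohydride reduction of the aldehyde, with alkyne and alkene inert.

Step 4
Reactants: 5 (3S)-3-(prop-1-en-2-yl)hept-5-yn-1-ol
Product: 6 tert-butyldimethyl{[(3S)-3-(prop-1-en-2-yl)hept-5-yn-1-yl]oxy}silane
Conditions: TBSCl, imidazole, CH2Cl2, rt
Reagents that add atoms: tert-butyldimethylsilyl chloride, CC(C)(C)[Si](C)(C)Cl
Why: Standard silyl protection, so that the free alcohol does not consume the zirconium hydride in step 5.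

Step 5
Reactants: 6 tert-butyldimethyl{[(3S)-3-(prop-1-en-2-yl)hept-5-yn-1-yl]oxy}silane
Product: 8 tert-butyl{[(3S,5E)-6-iodo-3-(prop-1-en-2-yl)hept-5-en-1-yl]oxy}dimethylsilane, via alkenylzirconocene chloride 7 (not isolated)
Conditions: Cp2Zr(H)Cl (1.5 equiv), THF, rt, dark; then I2, 0 °C
Reagents that add atoms: iodine, II
Why: Hydrozirconation–iodination, in which syn Zr–H addition (after equilibration) places zirconium on the less hindered methyl-bearing alkyne carbon and iodinolysis with retention gives the (E)-2-iodo-2-alkene that fixes the 7E geometry; the alkyne reacts much faster than the hindered 1,1-disubstituted alkene.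

Step 6
Reactants: 9 neryl acetate
Product: 10 (2Z)-5-(3,3-dimethyloxiran-2-yl)-3-methylpent-2-en-1-yl acetate (racemic)
Conditions: mCPBA (1.05 equiv), NaHCO3, CH2Cl2, 0 °C
Reagents that add atoms: 3-chloroperbenzoic acid, OOC(=O)c1cccc(Cl)c1
Why: Prilezhaev epoxidation, selective for the electron-rich terminal alkene because the 2,3-alkene is deactivated by the allylic acetate; the racemic oxirane carbon is removed in step 7.

Step 7
Reactants: 10 (2Z)-5-(3,3-dimethyloxiran-2-yl)-3-methylpent-2-en-1-yl acetate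
Product: 12 (2Z)-3-methyl-6-oxohex-2-en-1-yl acetate, via glycol 11 (not isolated)
Conditions: H5IO6 (1.3 equiv), THF/H2O, 0 °C
Reagents that add atoms: none
Why: Periodic acid hydrolyses the epoxide and cleaves the glycol (Malaprade cleavage) to the aldehyde and acetone, leaving the Z-allylic acetate intact.

Step 8
Reactants: 12 (2Z)-3-methyl-6-oxohex-2-en-1-yl acetate; 13 ethyl 2-[bis(2,2,2-trifluoroethoxy)phosphoryl]propanoate
Product: 15 ethyl (2Z,6Z)-8-acetoxy-2,6-dimethylocta-2,6-dienoate, via potassium phosphonate carbanion 14 (not isolated)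
Conditions: KN(SiMe3)2, 18-crown-6, THF, −78 °C
Reagents that add atoms: none
Why: Still–Gennari olefination, in which the electron-poor phosphonate under dissociating conditions eliminates kinetically to the (Z)-2-methyl-2-enoate, setting the 15Z geometry (oxygenated carbon cis to the chain).

Step 9
Reactants: 15 ethyl (2Z,6Z)-8-acetoxy-2,6-dimethylocta-2,6-dienoate
Product: 16 ethyl (2Z,6Z)-8-hydroxy-2,6-dimethylocta-2,6-dienoate
Conditions: K2CO3 (0.2 equiv), EtOH, 0 °C → rt
Reagents that add atoms: none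
Why: Base-catalysed transesterification removes the acetate, while the hindered α-methyl enoate is an ethyl ester in ethanol and stays unchanged.

Step 10
Reactants: 16 ethyl (2Z,6Z)-8-hydroxy-2,6-dimethylocta-2,6-dienoate
Product: 17 ethyl (2Z,6Z)-2,6-dimethyl-8-oxoocta-2,6-dienoate
Conditions: activated MnO2 (15 equiv), CH2Cl2, rt
Reagents that add atoms: none
Why: Heterogeneous MnO2 oxidation of the allylic alcohol to the enal, neutral conditions that preserve the neral-type Z geometry.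

Step 11
Reactants: 17 ethyl (2Z,6Z)-2,6-dimethyl-8-oxoocta-2,6-dienoate
Product: 18 ethyl (2Z,6Z)-2,6-dimethylnona-2,6,8-trienoate
Conditions: Ph3PCH3Br, KN(SiMe3)2, THF, −78 → 0 °C
Reagents that add atoms: methyltriphenylphosphonium bromide, C[P+](c1ccccc1)(c1ccccc1)c1ccccc1.[Br-]
Why: Wittig methylenation of the aldehyde gives the terminal 1,3-diene, the hindered conjugated ester being inert to the ylide at low temperature.

Step 12
Reactants: 18 ethyl (2Z,6Z)-2,6-dimethylnona-2,6,8-trienoate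
Product: 19 (2Z,6Z)-2,6-dimethylnona-2,6,8-trien-1-ol
Conditions: i-Bu2AlH (2.2 equiv), CH2Cl2, −78 °C
Reagents that add atoms: none
Why: 1,2-Reduction of the enoate by the aluminium hydride gives the Z-allylic alcohol without touching the diene.

Step 13
Reactants: 19 (2Z,6Z)-2,6-dimethylnona-2,6,8-trien-1-ol
Product: 20 tert-butyl{[(2Z,6Z)-2,6-dimethylnona-2,6,8-trien-1-yl]oxy}diphenylsilane
Conditions: TBDPSCl, imidazole, CH2Cl2, rt
Reagents that add atoms: tert-butyl(chloro)diphenylsilane, CC(C)(C)[Si](Cl)(c1ccccc1)c1ccccc1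
Why: Silylation with the robust TBDPS group, which survives steps 18–21 and is orthogonal to the TBS ether.

Step 14
Reactants: 21 furan-3-ylmethanol
Product: 22 3-(bromomethyl)furan
Conditions: PBr3, Et2O, 0 °C (used at once)
Reagents that add atoms: phosphorus tribromide, BrP(Br)Br
Why: SN2 bromination of the primary furylmethyl alcohol through its phosphite ester.

Step 15
Reactants: 22 3-(bromomethyl)furan; 23 trimethyl(prop-1-yn-1-yl)silane
Product: 25 [4-(furan-3-yl)but-1-yn-1-yl]trimethylsilane, via silylpropargyllithium 24 (not isolated)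
Conditions: n-BuLi, THF, −78 °C (23); then 22, −78 → −20 °C
Reagents that add atoms: none
Why: SN2 alkylation of the reactive furylmethyl bromide by the lithiated silylpropyne, the silyl group directing attack through the propargylic carbon.

Step 16
Reactants: 25 [4-(furan-3-yl)but-1-yn-1-yl]trimethylsilane
Product: 26 3-(but-3-yn-1-yl)furan
Conditions: K2CO3, MeOH, rt
Reagents that add atoms: none
Why: Methoxide-mediated protodesilylation of the alkynylsilane.

Step 17
Reactants: 26 3-(but-3-yn-1-yl)furan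
Product: 28 methyl 5-(furan-3-yl)pent-2-ynoate, via lithium acetylide 27 (not isolated)
Conditions: n-BuLi (1.0 equiv), THF, −78 °C; then ClCO2Me, −78 → 0 °C
Reagents that add atoms: methyl chloroformate, COC(=O)Cl
Why: Acetylide acylation with a chloroformate, the alkyne C–H being far more acidic than any furan C–H.

Step 18
Reactants: 20 tert-butyl{[(2Z,6Z)-2,6-dimethylnona-2,6,8-trien-1-yl]oxy}diphenylsilane; 8 tert-butyl{[(3S,5E)-6-iodo-3-(prop-1-en-2-yl)hept-5-en-1-yl]oxy}dimethylsilane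
Product: 30 tert-butyl{[(2Z,6Z,10E,13S)-15-[(tert-butyldimethylsilyl)oxy]-2,6,10-trimethyl-13-(prop-1-en-2-yl)pentadeca-2,6,10-trien-1-yl]oxy}diphenylsilane, via B-alkyl-9-BBN 29 (not isolated)
Conditions: 9-BBN-H (1.05 equiv), THF, 0 °C → rt (20); then H2O, 8, Pd(dppf)Cl2·CH2Cl2 (5 mol %), AsPh3, Cs2CO3, DMF, rt
Reagents that add atoms: none
Why: B-alkyl Suzuki–Miyaura coupling, in which 9-BBN adds only to the terminal CH2 of the 1,3-diene to give the homoallylic borane and the zerovalent palladium cycle couples it with the alkenyl iodide with retention, forming the C8–C9 bond of the target chain and completing the E,Z,Z-triene.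

Step 19
Reactants: 30 tert-butyl{[(2Z,6Z,10E,13S)-15-[(tert-butyldimethylsilyl)oxy]-2,6,10-trimethyl-13-(prop-1-en-2-yl)pentadeca-2,6,10-trien-1-yl]oxy}diphenylsilane
Product: 31 (3S,5E,9Z,13Z)-15-[(tert-butyldiphenylsilyl)oxy]-6,10,14-trimethyl-3-(prop-1-en-2-yl)pentadeca-5,9,13-trien-1-ol
Conditions: PPTS (0.2 equiv), MeOH/CH2Cl2, rt
Reagents that add atoms: none
Why: Acid-catalysed methanolysis removes the primary alkyl TBS ether selectively, the TBDPS ether being far more stable to acid.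

Step 20
Reactants: 31 (3S,5E,9Z,13Z)-15-[(tert-butyldiphenylsilyl)oxy]-6,10,14-trimethyl-3-(prop-1-en-2-yl)pentadeca-5,9,13-trien-1-ol
Product: 32 (3S,5E,9Z,13Z)-15-[(tert-butyldiphenylsilyl)oxy]-6,10,14-trimethyl-3-(prop-1-en-2-yl)pentadeca-5,9,13-trien-1-yl trifluoromethanesulfonate
Conditions: Tf2O, 2,6-lutidine, CH2Cl2, −78 °C (cold filtration, used at once)
Reagents that add atoms: trifluoromethanesulfonic anhydride, O=S(=O)(OS(=O)(=O)C(F)(F)F)C(F)(F)F
Why: O-Sulfonylation of the primary alcohol at low temperature with a hindered base gives the electrophile needed for a polar alkylation.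

Step 21
Reactants: 32 (3S,5E,9Z,13Z)-15-[(tert-butyldiphenylsilyl)oxy]-6,10,14-trimethyl-3-(prop-1-en-2-yl)pentadeca-5,9,13-trien-1-yl trifluoromethanesulfonate; 28 methyl 5-(furan-3-yl)pent-2-ynoate
Product: 33 methyl (2Z,5R,7E,11Z,15Z)-17-[(tert-butyldiphenylsilyl)oxy]-2-[3-(furan-3-yl)propylidene]-8,12,16-trimethyl-5-(prop-1-en-2-yl)heptadeca-7,11,15-trienoate
Conditions: (IPr)CuCl (10 mol %; IPr = 1,3-bis(2,6-diisopropylphenyl)imidazol-2-ylidene), CsF (2.5 equiv), (Me2HSi)2O (1.5 equiv), 28 (1.3 equiv), toluene/1,4-dioxane 1:1, 0 °C → rt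
Reagents that add atoms: none
Why: Proposed new method: copper-hydride-catalysed reductive α-alkylation of a 2-ynoate with a primary alkyl triflate, in which the monovalent copper hydride (from the copper fluoride and the hydrosilane) adds syn across 28 with hydride to C3 and copper to the ester-bearing C2, and the resulting α-cuprio enoate/copper allenolate is C-alkylated by 32 in an SN2 step on the side of the new vinylic hydrogen (anti to the furylethyl group), so that the C2–C3 bond and the 2Z geometry are set together while CsF returns the copper triflate to the fluoride; the path is polar on purpose, because an alkyl radical at this carbon would be a 5-hexenyl radical and cyclise, and the closest known reaction types are the copper-hydride anti-Markovnikov hydroalkylation of terminal alkynes with alkyl triflates and the copper-hydride reductive aldol reaction of ynoates.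

Step 22
Reactants: 33 methyl (2Z,5R,7E,11Z,15Z)-17-[(tert-butyldiphenylsilyl)oxy]-2-[3-(furan-3-yl)propylidene]-8,12,16-trimethyl-5-(prop-1-en-2-yl)heptadeca-7,11,15-trienoate
Product: 34 methyl (2Z,5R,7E,11Z,15Z)-2-[3-(furan-3-yl)propylidene]-17-hydroxy-8,12,16-trimethyl-5-(prop-1-en-2-yl)heptadeca-7,11,15-trienoate
Conditions: Bu4NF, AcOH, THF, 0 °C → rt
Reagents that add atoms: none
Why: Fluoride-mediated desilylation, buffered with acetic acid so that the Z-enoate is not exposed to a basic medium.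

Step 23
Reactants: 34 methyl (2Z,5R,7E,11Z,15Z)-2-[3-(furan-3-yl)propylidene]-17-hydroxy-8,12,16-trimethyl-5-(prop-1-en-2-yl)heptadeca-7,11,15-trienoate
Product: 35 (2Z,5R,7E,11Z,15Z)-2-[3-(furan-3-yl)propylidene]-17-hydroxy-8,12,16-trimethyl-5-(prop-1-en-2-yl)heptadeca-7,11,15-trienoic acid
Conditions: LiOH·H2O (5 equiv), THF/MeOH/H2O, rt → 35 °C; then 1 M HCl to pH 4
Reagents that add atoms: lithium hydroxide, [Li+].[OH-]
Why: Saponification by acyl–oxygen cleavage under mild conditions, to which 2-alkyl-(Z)-2-enoates, the furan and the allylic alcohol are stable, gives the target with the carvone-derived 5R centre unchanged.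

**Compound list**
1 | (R)-(−)-carvone, (5R)-2-methyl-5-(prop-1-en-2-yl)cyclohex-2-en-1-one | CC1=CC[C@H](CC1=O)C(C)=C | starting material
2 | (1R,4R,6R)-1-methyl-4-(prop-1-en-2-yl)-7-oxabicyclo[4.1.0]heptan-2-one | C=C(C)[C@H]1CC(=O)[C@]2(C)O[C@@H]2C1 | intermediate
3 | p-toluenesulfonylhydrazone of 2 (ring stereocentres as in 2) | C=C(C)[C@H]1CC(=NNS(=O)(=O)c2ccc(C)cc2)[C@]2(C)O[C@@H]2C1 | intermediate
4 | (3S)-3-(prop-1-en-2-yl)hept-5-ynal | O=CC[C@H](CC#CC)C(C)=C | intermediate
5 | (3S)-3-(prop-1-en-2-yl)hept-5-yn-1-ol | OCC[C@H](CC#CC)C(C)=C | intermediate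
6 | tert-butyldimethyl{[(3S)-3-(prop-1-en-2-yl)hept-5-yn-1-yl]oxy}silane | CC#CC[C@@H](CCO[Si](C)(C)C(C)(C)C)C(C)=C | intermediate
7 | chlorobis(cyclopentadienyl)[(2E,5S)-7-[(tert-butyldimethylsilyl)oxy]-5-(prop-1-en-2-yl)hept-2-en-2-yl]zirconium | C/C(=C\C[C@@H](CCO[Si](C)(C)C(C)(C)C)C(C)=C)[Zr](Cl)(C1C=CC=C1)C1C=CC=C1 | intermediate
8 | tert-butyl{[(3S,5E)-6-iodo-3-(prop-1-en-2-yl)hept-5-en-1-yl]oxy}dimethylsilane | C/C(I)=C\C[C@@H](CCO[Si](C)(C)C(C)(C)C)C(C)=C | intermediate
9 | neryl acetate, (2Z)-3,7-dimethylocta-2,6-dien-1-yl acetate | CC(C)=CCC/C(C)=C\COC(C)=O | starting material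
10 | (2Z)-5-(3,3-dimethyloxiran-2-yl)-3-methylpent-2-en-1-yl acetate (racemic) | CC(=O)OC/C=C(/C)CCC1OC1(C)C | intermediate
11 | (2Z)-6,7-dihydroxy-3,7-dimethyloct-2-en-1-yl acetate (racemic) | CC(=O)OC/C=C(/C)CCC(O)C(C)(C)O | intermediate
12 | (2Z)-3-methyl-6-oxohex-2-en-1-yl acetate | CC(=O)OC/C=C(/C)CCC=O | intermediate
13 | ethyl 2-[bis(2,2,2-trifluoroethoxy)phosphoryl]propanoate | CCOC(=O)C(C)P(=O)(OCC(F)(F)F)OCC(F)(F)F | starting material
14 | potassium salt (α-carbanion) of 13 | CCOC(=O)[C-](C)P(=O)(OCC(F)(F)F)OCC(F)(F)F.[K+] | intermediate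
15 | ethyl (2Z,6Z)-8-acetoxy-2,6-dimethylocta-2,6-dienoate | CCOC(=O)/C(C)=C\CC/C(C)=C\COC(C)=O | intermediate
16 | ethyl (2Z,6Z)-8-hydroxy-2,6-dimethylocta-2,6-dienoate | CCOC(=O)/C(C)=C\CC/C(C)=C\CO | intermediate
17 | ethyl (2Z,6Z)-2,6-dimethyl-8-oxoocta-2,6-dienoate | CCOC(=O)/C(C)=C\CC/C(C)=C\C=O | intermediate
18 | ethyl (2Z,6Z)-2,6-dimethylnona-2,6,8-trienoate | CCOC(=O)/C(C)=C\CC/C(C)=C\C=C | intermediate
19 | (2Z,6Z)-2,6-dimethylnona-2,6,8-trien-1-ol | OC/C(C)=C\CC/C(C)=C\C=C | intermediate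
20 | tert-butyl{[(2Z,6Z)-2,6-dimethylnona-2,6,8-trien-1-yl]oxy}diphenylsilane | C=C/C=C(/C)CC/C=C(/C)CO[Si](c1ccccc1)(c1ccccc1)C(C)(C)C | intermediate
21 | furan-3-ylmethanol | OCc1ccoc1 | starting material
22 | 3-(bromomethyl)furan | BrCc1ccoc1 | intermediate
23 | trimethyl(prop-1-yn-1-yl)silane | CC#C[Si](C)(C)C | starting material
24 | [3-(trimethylsilyl)prop-2-yn-1-yl]lithium | [Li]CC#C[Si](C)(C)C | intermediate
25 | [4-(furan-3-yl)but-1-yn-1-yl]trimethylsilane | C[Si](C)(C)C#CCCc1ccoc1 | intermediate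
26 | 3-(but-3-yn-1-yl)furan | C#CCCc1ccoc1 | intermediate
27 | lithium 4-(furan-3-yl)but-1-yn-1-ide | [Li]C#CCCc1ccoc1 | intermediate
28 | methyl 5-(furan-3-yl)pent-2-ynoate | COC(=O)C#CCCc1ccoc1 | intermediate
29 | 9-{(3Z,7Z)-9-[(tert-butyldiphenylsilyl)oxy]-4,8-dimethylnona-3,7-dien-1-yl}-9-borabicyclo[3.3.1]nonane | B1(CC/C=C(/C)CC/C=C(/C)CO[Si](c2ccccc2)(c2ccccc2)C(C)(C)C)C2CCCC1CCC2 | intermediate
30 | tert-butyl{[(2Z,6Z,10E,13S)-15-[(tert-butyldimethylsilyl)oxy]-2,6,10-trimethyl-13-(prop-1-en-2-yl)pentadeca-2,6,10-trien-1-yl]oxy}diphenylsilane | C=C(C)[C@@H](C/C=C(\C)CC/C=C(/C)CC/C=C(/C)CO[Si](c1ccccc1)(c1ccccc1)C(C)(C)C)CCO[Si](C)(C)C(C)(C)C | intermediate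
31 | (3S,5E,9Z,13Z)-15-[(tert-butyldiphenylsilyl)oxy]-6,10,14-trimethyl-3-(prop-1-en-2-yl)pentadeca-5,9,13-trien-1-ol | C=C(C)[C@@H](C/C=C(\C)CC/C=C(/C)CC/C=C(/C)CO[Si](c1ccccc1)(c1ccccc1)C(C)(C)C)CCO | intermediate
32 | (3S,5E,9Z,13Z)-15-[(tert-butyldiphenylsilyl)oxy]-6,10,14-trimethyl-3-(prop-1-en-2-yl)pentadeca-5,9,13-trien-1-yl trifluoromethanesulfonate | C=C(C)[C@@H](C/C=C(\C)CC/C=C(/C)CC/C=C(/C)CO[Si](c1ccccc1)(c1ccccc1)C(C)(C)C)CCOS(=O)(=O)C(F)(F)F | intermediate
33 | methyl (2Z,5R,7E,11Z,15Z)-17-[(tert-butyldiphenylsilyl)oxy]-2-[3-(furan-3-yl)propylidene]-8,12,16-trimethyl-5-(prop-1-en-2-yl)heptadeca-7,11,15-trienoate | C=C(C)[C@@H](C/C=C(\C)CC/C=C(/C)CC/C=C(/C)CO[Si](c1ccccc1)(c1ccccc1)C(C)(C)C)CC/C(=C/CCc1ccoc1)C(=O)OC | intermediate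
34 | methyl (2Z,5R,7E,11Z,15Z)-2-[3-(furan-3-yl)propylidene]-17-hydroxy-8,12,16-trimethyl-5-(prop-1-en-2-yl)heptadeca-7,11,15-trienoate | C=C(C)[C@@H](C/C=C(\C)CC/C=C(/C)CC/C=C(/C)CO)CC/C(=C/CCc1ccoc1)C(=O)OC | intermediate
35 | (2Z,5R,7E,11Z,15Z)-2-[3-(furan-3-yl)propylidene]-17-hydroxy-8,12,16-trimethyl-5-(prop-1-en-2-yl)heptadeca-7,11,15-trienoic acid (CNP0258614.1) | C=C(C)[C@@H](C/C=C(\C)CC/C=C(/C)CC/C=C(/C)CO)CC/C(=C/CCc1ccoc1)C(=O)O | target

**Step count and risks**
Total step count: 23. Longest linear sequence: 14 steps (steps 6–13, then 18–23, from neryl acetate).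

Step 21 (the proposed new step) is the most likely to fail. The copper allenolate may be silylated or protonated faster than it is alkylated, giving the simple Z-enoate; the triflate may be reduced; or 32 may cyclise by π-participation of the 7E alkene. The fallback uses known chemistry, sets out from alcohol 31 and ynoate 28, and comes back at 33. Alcohol 31 is converted with I2, PPh3 and imidazole into tert-butyl{[(2Z,6Z,10E,13S)-15-iodo-2,6,10-trimethyl-13-(prop-1-en-2-yl)pentadeca-2,6,10-trien-1-yl]oxy}diphenylsilane F5. Lithium–iodine exchange (t-BuLi, Et2O, −78 °C, where the 5-hexenyllithium does not cyclise) and trapping with 9-methoxy-9-BBN give lithium methoxy{(3R,5E,9Z,13Z)-15-[(tert-butyldiphenylsilyl)oxy]-6,10,14-trimethyl-3-(prop-1-en-2-yl)pentadeca-5,9,13-trien-1-yl}(cyclooctane-1,5-diyl)borate F6. In parallel, 28 undergoes α-selective syn hydrostannation (Bu3SnH, Pd(PPh3)4, THF) to methyl (2E)-5-(furan-3-yl)-2-(tributylstannyl)pent-2-enoate F7, and iododestannylation (I2, CH2Cl2, 0 °C) gives methyl (2E)-5-(furan-3-yl)-2-iodopent-2-enoate F8. B-alkyl Suzuki–Miyaura coupling of F6 with F8 (Pd(dppf)Cl2·CH2Cl2, AsPh3, K3PO4, DMF/H2O, rt) proceeds with retention and gives 33.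

Step 5 may give the regioisomeric alkenyl iodide, or the excess zirconium hydride needed for regio-equilibration may attack the isopropenyl group. The fallback sets out from 6 and comes back at 8. Copper-catalysed syn borylcupration–protonation (CuCl, Xantphos, NaOtBu, B2pin2, MeOH, THF, rt) involves no hydride that can reduce the isopropenyl group, and gives tert-butyldimethyl{[(3S,5Z)-3-(prop-1-en-2-yl)-6-(4,4,5,5-tetramethyl-1,3,2-dioxaborolan-2-yl)hept-5-en-1-yl]oxy}silane F1, with boron on the methyl-bearing carbon; the minor regioisomer is removed by chromatography. Iododeboronation with retention (NaOH, then I2, THF/H2O, 0 °C) returns 8.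

Step 18 joins the two most valuable fragments. It may suffer from imperfect regiocontrol in the diene hydroboration or from slow transmetalation onto the hindered alkenyl iodide. The fallback sets out from 20 and 8 and comes back at 30. Triene 20 is hydroborated as in step 18 and the borane 29 is oxidised (NaBO3·4H2O) to (3Z,7Z)-9-[(tert-butyldiphenylsilyl)oxy]-4,8-dimethylnona-3,7-dien-1-ol F2, which is purified at this stage. I2, PPh3 and imidazole give tert-butyl{[(2Z,6Z)-9-iodo-2,6-dimethylnona-2,6-dien-1-yl]oxy}diphenylsilane F3. t-BuLi (Et2O, −78 °C) followed by ZnCl2 gives chloro{(3Z,7Z)-9-[(tert-butyldiphenylsilyl)oxy]-4,8-dimethylnona-3,7-dien-1-yl}zinc F4, which undergoes Negishi coupling with 8 (Pd(PPh3)4, THF, rt → 40 °C) to give 30.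

**Further compounds**
F1 | step 5 | tert-butyldimethyl{[(3S,5Z)-3-(prop-1-en-2-yl)-6-(4,4,5,5-tetramethyl-1,3,2-dioxaborolan-2-yl)hept-5-en-1-yl]oxy}silane | C/C(B1OC(C)(C)C(C)(C)O1)=C\C[C@@H](CCO[Si](C)(C)C(C)(C)C)C(C)=C
F2 | step 18 | (3Z,7Z)-9-[(tert-butyldiphenylsilyl)oxy]-4,8-dimethylnona-3,7-dien-1-ol | OCC/C=C(/C)CC/C=C(/C)CO[Si](c1ccccc1)(c1ccccc1)C(C)(C)C
F3 | step 18 | tert-butyl{[(2Z,6Z)-9-iodo-2,6-dimethylnona-2,6-dien-1-yl]oxy}diphenylsilane | ICC/C=C(/C)CC/C=C(/C)CO[Si](c1ccccc1)(c1ccccc1)C(C)(C)C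
F4 | step 18 | chloro{(3Z,7Z)-9-[(tert-butyldiphenylsilyl)oxy]-4,8-dimethylnona-3,7-dien-1-yl}zinc | Cl[Zn]CC/C=C(/C)CC/C=C(/C)CO[Si](c1ccccc1)(c1ccccc1)C(C)(C)C
F5 | step 21 | tert-butyl{[(2Z,6Z,10E,13S)-15-iodo-2,6,10-trimethyl-13-(prop-1-en-2-yl)pentadeca-2,6,10-trien-1-yl]oxy}diphenylsilane | C=C(C)[C@@H](C/C=C(\C)CC/C=C(/C)CC/C=C(/C)CO[Si](c1ccccc1)(c1ccccc1)C(C)(C)C)CCI
F6 | step 21 | lithium methoxy{(3R,5E,9Z,13Z)-15-[(tert-butyldiphenylsilyl)oxy]-6,10,14-trimethyl-3-(prop-1-en-2-yl)pentadeca-5,9,13-trien-1-yl}(cyclooctane-1,5-diyl)borate | C=C(C)[C@@H](C/C=C(\C)CC/C=C(/C)CC/C=C(/C)CO[Si](c1ccccc1)(c1ccccc1)C(C)(C)C)CC[B-]1(OC)C2CCCC1CCC2.[Li+]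
F7 | step 21 | methyl (2E)-5-(furan-3-yl)-2-(tributylstannyl)pent-2-enoate | CCCC[Sn](CCCC)(CCCC)/C(C(=O)OC)=C/CCc1ccoc1
F8 | step 21 | methyl (2E)-5-(furan-3-yl)-2-iodopent-2-enoate | I/C(C(=O)OC)=C/CCc1ccoc1
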